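The data were computed from invented constants.

Every charged substrate molecule stands as solid, dissolved substrate (the starting material), first product, bis adduct or triple product, so these forms sum to 100% of the charge, and coupling partner moves it along that row.

| setting | eta | epsilon | Saturday's | Tuesday's |
|---|---|---|---|---|
| solid substrate | 2 M | 2 M | 2.0 M | 2.0 M |
| coupling partner | 0.70 M | 1.8 M | 1.00 M | 2.40 M |
| remark | run made earlier | run made earlier |  |  |
| time |  |  | 5.0 h | 5.0 h |

- eta (time / h: first product / %): 0.417: 2.5; 0.667: 6.1; 1.00: 6.9; 2.00: 10.9; 3.00: 10.8; 5.00: 14.8
- epsilon (time / h: first product / %): 0.333: 4.7; 1.00: 13.2; 2.00: 14.1; 2.50: 17.4; 4.00: 17.2; 5.00: 16.2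

(each reading ± 1 percentage point)

- as a solid, counted per litre of solution: solid substrate
- at the start none of the solid substrate is in solution

- which of these holds the largest part of the solid substrate at the end of Saturday's (solid substrate / first product / bis adduct / triple product)
- which of these holds the largest part of the solid substrate at the end of Tuesday's (solid substrate / first product / bis adduct / triple product)
- final first product in Saturday's, as a percentage of the solid substrate charged

Take the main step first. If the solid holds the dissolved level steady, first product forms pseudo-first-order in partner, at k′[coupling partner]. The eta reading at 1.00 h gives k′ ≈ 0.197 h⁻¹, and that rate, held at Saturday's full charge, gives 49.3% first product.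

Now add first product + partner into bis adduct. Its rate also carries [coupling partner], so partner cancels from the ratio of making to using. The epsilon readings from 2.50 h on average 16.9%: this reading is taken here as the ceiling, a working estimate of the [first product] at which both steps run equally fast; it carries the scatter of the readings, and the course may still be rising there.

Then let partner run down. Near the ceiling each substrate molecule takes two partners, triple product aside, so partner falls with constant 2k′ and 13.9% is reckoned to remain at 5.0 h. Taking it as used up, and with u the progress in ceiling units, [first product] = ceiling·(1 − e^−u), substrate reacted = ceiling·u and partner used = ceiling·(2·u − 1).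

Saturday's then has u = 1.98 and first product 14.6%, with 66.5% of the substrate unreacted. Tuesday's has u = 4.04, so bis adduct is reckoned at 51.8%, more than the 31.5% reckoned unreacted.

The forecast, unlike this reckoning, names solid substrate for Tuesday's; it gives solid substrate for Saturday's and 14.5% (11.5% to 17.5%) of first product: “About 1 M stays solid, still more than any product.”

Saturday's ends with solid substrate ahead at 60.8% and first product at 15.0%; Tuesday's ends with bis adduct at 38.5%.

    starting material + coupling partner → first product (k = 4.76 × 10⁻⁴ M⁻¹ s⁻¹)
    coupling partner + first product → bis adduct (k = 2.28 × 10⁻⁴ M⁻¹ s⁻¹)
    coupling partner + bis adduct ⇌ triple product (K = 0.650 M⁻¹, k = 0.00164 M⁻¹ s⁻¹)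
    solid substrate ⇌ starting material, rate k4*(cs4 - [starting material]) while solid is left; crystals form when [starting material] > cs4 (solubility = 0.190 M, k = 0.00370 s⁻¹)

At 5.00 h in Saturday's, the main step uses partner 1.3 times as fast as the second step, with first product at 15.0% and 15.7% standing at 50.0 h. For the neighbour charged with 2.5 M of partner, the same reckoning gives 16.7%, and that flask ends at 17.6%.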